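The last two readings of the red run average 89.6% of ring from a charge of 0.23 M. Its readings at 60.0 min and 80.0 min differ by less than their scatter of 1 percentage point, so we read the value at 80 min as an end value.

| flask | substrate | remark | time |
|---|---|---|---|
| red | 0.23 M | run made earlier |  |
| maple | 0.40 M |  | 80 min |
| oak | 0.20 M |  | 80 min |
| ash | 0.56 M |  | 80 min |
| birch | 1.2 M |  | 80 min |
| larch | 2.5 M |  | 80 min |

red run (percent of the substrate charged)

| time / min | ring / % |
|---|---|
| 15.0 | 76.5 |
| 30.0 | 82.3 |
| 50.0 | 88.4 |
| 60.0 | 89.9 |
| 80.0 | 89.3 |

(each reading ± 1 percentage point)

- the flasks put in order of amount of ring, in percent of the substrate charged, best first, at 80 min (maple / oak / ash / birch / larch)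
- the amount of ring, in percent of the substrate charged of the flask you put first, at 80 min
- the amount of ring, in percent of the substrate charged of the flask you put last, at 80 min

Our own reckoning assumes that substrate goes two ways: ring closure, first order, and a side reaction in which two substrate molecules meet, second order, using two per turn. Divide one rate by the other and time drops out. Of the substrate used at concentration c, the share becoming ring is c\*/(c\* + c), where c\* is the closure constant over 2 times the side constant; the expression has the shape of a saturation term with a Km. Summing that share from the charge C down to nothing gives ring as a fraction of the charge: (c\*/C) ln(1 + C/c\*). Solved for that average of the red run, this gives, as a reading with the scatter of that run, the crossover concentration c\*, the substrate level at which the two paths use substrate equally fast (the effective molarity), 0.952 M.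

Ring then falls as the charge rises, so we rank the flasks by charge. Oak, with 0.20 M, comes first at 90.8%. Larch, with 2.5 M, comes last at 49.1%.

The forecast gives oak > maple > ash > birch > larch, with 91% (87% to 95%) for oak and 47% (27% to 62%) for larch, holding that “dilution should favour ring”. For larch it stands lower than our figure, since it shades that flask down.

The flasks give oak > maple > ash > birch > larch, with 89.6% in oak and 46.8% in larch.

    substrate → ring (k = 0.225 min⁻¹)
    2 substrate → open dimer (k = 0.149 M⁻¹ min⁻¹)
    crystals ⇌ ring, rate k3*(cs3 - [ring]) while solid is left; crystals form when [ring] > cs3 (solubility = 0.120 M, k = 0.131 min⁻¹)
    substrate ⇌ dormant form (K = 0.640, k = 0.0416 min⁻¹)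

In oak, ring closure uses substrate 3.8 times as fast as open dimer formation at the start and 9.5 times as fast at 3.10 min. Oak's ring has moved by 5 points, which is below the forecast's low end of 87%, at 0.324 M of substrate or in a run cut to 26.5 min. Our 0.952 M gave 90.8% for oak against 89.6%, and for a neighbour flask like oak but with 0.34 M of substrate it gives 85.5% against 84.0%.

The readings come from a simulation with made-up constants.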